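## The problem

1. Target 15 is epioritin-(4β→6)-epioritin-4β-ol. It consists of two (2R,3R)-2,3-cis-7,8,4'-trihydroxyflavan units: the upper has rings A (benzo), B (4-hydroxyphenyl) and C (pyran), the lower has rings D, E and F in the same order, and a bond joins C4 of ring C to C6 of ring D.
2. The six stereocentres form two triads. In both, C2/C3 are cis and C3/C4 trans, so ring D on C4 of ring C and the hydroxyl on C4 of ring F both stand anti to the neighbouring 3-OH.
3. C3 can control C4, because a nucleophile takes a C4 cation anti to the 3-oxygen. Nothing in a finished ring favours 2,3-cis: additions to a chromene come anti to the 2-aryl group, and invertive closure of the syn-diol of an (E)-alkene gives 2,3-trans.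
4. The interflavanyl bond is the hardest bond. Rings A and D are pyrogallol-type and lack a 5-oxygen, so the C4 cation of the upper unit is poorly stabilised and C6 of ring D is a weak carbon nucleophile that competes with its own oxygens. The lower unit also carries a 4-OH that ionises under the same conditions.
5. The fragile groups are that benzylic 4-OH (acid, hydrogenolysis), the interflavanyl bond (acid), the two catechols (base and air) and the two 4-oxybenzylic C2-O1 bonds.
6. The enabling feature lies in ring D. C4 of ring C (on C6) and C4 of ring F (on C4a) are meta to each other. Each is ortho to one and para to the other of the same two donor oxygens, O1 of ring F on C8a and the oxygen on C7. One hydride-abstracting quinone can therefore raise both carbons from CH2 to the cation level.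
7. C4 of ring C is also bonded to C4a of ring A, the only free position ortho to O1 of ring C and para to the oxygen on C7 of ring A. Ring A can close this bond from within while water serves the cation in ring F.
8. Both halves hold the same string aryl-O1-C2(aryl)-C3(O)-C4 in the same configuration, so one small chiral epoxide can be used twice.

## Retrosynthesis

**15 ⇒ 14.** The six phenolic O-benzyl bonds are cut. Benzyl ethers survive every reagent of the route and come off without acid or base, which the catechols and the 4-OH need. The forward step must spare the benzylic C4-OH of ring F.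

**14 ⇒ 12 (key cut).**
- Two bonds on the two carbons that flank ring D are cut together: C4(ring C)-C4a(ring A) and C4(ring F)-OH.
- The neighbouring cut C4(ring C)-C6(ring D) asks the weak nucleophile ring D to meet the weakly stabilised cation of ring A. The chosen cut reverses the roles: ring D, with two donors in the right places, carries the charge, and ring A is held at bonding distance by the tether O1-C2-C3.
- Precursor 12 has one ring, two stereocentres and one oxygen fewer than 14, and both positions to be functionalised are plain methylene groups.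
- The forward reaction must abstract hydride twice, close ring C anti to the 3-OH (through 13) and let water enter ring F anti to its 3-OH.

**12 ⇒ 10 + 8.** The interflavanyl bond C4(ring C)-C6(ring D) is cut, now as an aryl-CH2 bond next to a carbinol. It becomes the opening of terminal epoxide 8 at its unsubstituted carbon by the C6 organometallic 11 made from iodide 10. The halogen fixes the regiochemistry and no stereocentre is formed, so the hardest bond of the target is reduced to an SN2 reaction on a primary carbon.

**10 ⇒ 9 ⇒ 8.** First C6-I is cut, then C4(ring F)-C4a(ring D). Flavan-3-ol 9 is the product of epoxide 8 reacting with its own aryl ether ring. Closure at C4-C4a leaves O1-C2 and C3-O untouched, so the threo relation of 8 becomes 2,3-cis without oxidation and reduction at C3. Both halves of 12 thus come from 8.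

**8 ⇒ 7 + 4.** O1-C2 is cut. An invertive Mitsunobu etherification turns an erythro epoxy alcohol into the threo ether. The erythro isomer 7 is the one that a Sharpless kinetic resolution delivers. Closing O1-C2 last on a ring, the neighbouring option, would give 2,3-trans from the readily made syn-diols.

**7 ⇒ 6 ⇒ 5.** The oxirane oxygen is removed, then the vinyl-carbinol bond is cut. Racemic 6 comes from aldehyde 5 in one step. One reagent-controlled step selects the carbinol configuration and creates the oxirane stereocentre.

**4 ⇒ 3 ⇒ 2 ⇒ 1.** The phenolic oxygen is traced back through formate 3 to the formyl group of 2. This distinguishes one oxygen of a pyrogallol from the other two at the start, from catechol aldehyde 1.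

## Roads not taken

**Alternative 1:** (the most obvious)
- Cut: C4(ring C)-C6(ring D) between two finished flavans.
- Forward key step: thiophilic or Lewis-acid activation of the 4β-benzylsulfanyl flavan-3-ol A1 in the presence of the protected flavan-3,4-diol A2, to give 14.
- Ring A gives a poorly stabilised cation and ring D is a weak nucleophile with O-alkylation as a side path.
- A2 ionises at its own C4 under the same conditions, so self-condensation, chain growth and C4 epimerisation compete, and an excess of A2 is needed.
- A1 and A2 each need their own C4 oxidation of 9. The chosen plan needs one oxidation step for both carbons and never exposes a 4-OH to a Lewis acid.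

**Alternative 2:**
- Cut: the same bond at the coumarin stage, and C2-C1' of ring B later.
- Forward key step: asymmetric 1,4-addition of boronic acid A4 to 7,8-bis(benzyloxy)coumarin A3 with Rh(acac)(C2H4)2 and a chiral bisphosphine, to give dihydrocoumarin A5. Enolate hydroxylation, aryllithium addition to the lactone and silane reduction at C2 would follow.
- C4 would be set by the catalyst, and the hydroxylation should come anti to ring D.
- Hydride delivery to the C2 oxocarbenium ion is expected anti to the pseudo-axial ring D. That places ring B cis to ring D, the wrong relation at C2.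
- Four further steps would run on the full-size intermediate, and the ortho-alkoxy boronic acid A4 is prone to protodeboronation.

**Alternative 3:**
- Cut: C3-C4 of ring C.
- Forward key step: addition of styrylboronate A7 to the ortho-quinone methide released from benzhydrol A6, under a chiral 3,3'-dibromobinaphthol catalyst, to give triarylpropene A8. Asymmetric dihydroxylation and Mitsunobu closure would follow.
- C4 would be set well. However, a syn-diol from an (E)-alkene closed with inversion at C2 gives the 2,3-trans dimer A9.
- Correction at C3 goes through a flavan-3-one flanked by the doubly benzylic C4-H and by C2-H, where epimerisation is likely. Hydride would also have to come from the face covered by ring D.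
- The chosen plan sets the 2,3-cis relation in the small epoxide 8 and does not touch it afterwards.

Key step: step 9

Remark on the chemistry: in step 9 the acyclic methylene group is assumed to react first, so that 13 is the intermediate. The reverse order of the two oxidations leads to the same product 14.

## Steps

Step 1
Reactants: 1 2,3-dihydroxybenzaldehyde
Product: 2 2,3-bis(benzyloxy)benzaldehyde
Conditions: BnBr (2.2 equiv), K2CO3, DMF, 60 °C
Reagents that add atoms: benzyl bromide, BrCc1ccccc1
Why: Williamson etherification of both phenols; the aldehyde is inert to carbonate.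

Step 2
Reactants: 2 2,3-bis(benzyloxy)benzaldehyde
Product: 4 2,3-bis(benzyloxy)phenol, via aryl formate 3 (not isolated)
Conditions: mCPBA, CH2Cl2, rt; then K2CO3 (cat.), MeOH, rt
Reagents that add atoms: meta-chloroperbenzoic acid, O=C(OO)c1cccc(Cl)c1
Why: Baeyer-Villiger (Dakin-type) oxidation, in which the electron-rich aryl group migrates to give formate 3; methanolysis in the same flask frees the phenol, and the benzyl ethers are inert.

Step 3
Reactants: 5 4-(benzyloxy)benzaldehyde
Product: 6 rac-1-[4-(benzyloxy)phenyl]prop-2-en-1-ol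
Conditions: CH2=CHMgBr, THF, 0 °C
Reagents that add atoms: vinylmagnesium bromide, C=C[Mg]Br
Why: Grignard 1,2-addition to an aromatic aldehyde; the racemate is what the following resolution needs.

Step 4
Reactants: 6 rac-1-[4-(benzyloxy)phenyl]prop-2-en-1-ol
Product: 7 (S)-[4-(benzyloxy)phenyl][(2R)-oxiran-2-yl]methanol (erythro)
Conditions: Ti(OiPr)4 (15 mol%), L-(+)-DIPT (18 mol%), t-BuOOH (0.5 equiv), 4 Å MS, CH2Cl2, -20 °C
Reagents that add atoms: tert-butyl hydroperoxide, CC(C)(C)OO
Why: Sharpless kinetic resolution by asymmetric epoxidation: with L-(+)-tartrate the (R)-enantiomer of 6 reacts faster and gives the erythro epoxy alcohol, so the reagent selects the carbinol centre and creates the oxirane centre (later C3); the slower (S)-enantiomer of 6 stays behind and is separated.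

Step 5
Reactants: 7 (S)-[4-(benzyloxy)phenyl][(2R)-oxiran-2-yl]methanol; 4 2,3-bis(benzyloxy)phenol
Product: 8 (2R)-2-{(R)-[2,3-bis(benzyloxy)phenoxy][4-(benzyloxy)phenyl]methyl}oxirane (threo)
Conditions: PPh3, DIAD, toluene, 0 °C to rt
Reagents that add atoms: none
Why: Mitsunobu etherification with SN2 inversion at the carbinol carbon (later C2) converts the erythro alcohol into the threo ether, the open-chain form of 2,3-cis; the electron-withdrawing oxirane next to the reacting carbon should hold back ionisation of the 4-benzyloxybenzylic oxyphosphonium ion, and the oxirane carbon is not touched.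

Step 6
Reactants: 8 (2R)-2-{(R)-[2,3-bis(benzyloxy)phenoxy][4-(benzyloxy)phenyl]methyl}oxirane
Product: 9 (2R,3R)-7,8-bis(benzyloxy)-2-[4-(benzyloxy)phenyl]chroman-3-ol (tri-O-benzyl-epioritin)
Conditions: AuCl3 (3 mol%), AgOTf (9 mol%), 2,6-di-tert-butyl-4-methylpyridine (5 mol%), ClCH2CH2Cl, rt
Reagents that add atoms: none
Why: Friedel-Crafts cyclialkylation of an aryl glycidyl ether to a chroman-3-ol (6-endo-tet at the unsubstituted oxirane carbon), a known reaction type for electron-rich aryl ethers; the oxirane oxygen is the most basic site, and the attacking carbon is the only free ortho position and lies para to a benzyloxy group. C2 and C3 keep all their bonds, so threo becomes 2,3-cis.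

Step 7
Reactants: 9 (2R,3R)-7,8-bis(benzyloxy)-2-[4-(benzyloxy)phenyl]chroman-3-ol
Product: 10 (2R,3R)-7,8-bis(benzyloxy)-2-[4-(benzyloxy)phenyl]-6-iodochroman-3-ol
Conditions: NIS, CF3CO2H (cat.), MeCN, 0 °C, dark
Reagents that add atoms: N-iodosuccinimide, O=C1CCC(=O)N1I
Why: Electrophilic aromatic iodination; C6 is para to O1 and ortho to the 7-benzyloxy group, whereas C5 is activated only by the twisted middle 8-benzyloxy group, and the monoalkoxy ring is much less reactive.

Step 8
Reactants: 10 (2R,3R)-7,8-bis(benzyloxy)-2-[4-(benzyloxy)phenyl]-6-iodochroman-3-ol; 8 (2R)-2-{(R)-[2,3-bis(benzyloxy)phenoxy][4-(benzyloxy)phenyl]methyl}oxirane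
Product: 12 (2R,3R)-7,8-bis(benzyloxy)-2-[4-(benzyloxy)phenyl]-6-{(2R,3R)-3-[2,3-bis(benzyloxy)phenoxy]-3-[4-(benzyloxy)phenyl]-2-hydroxypropyl}chroman-3-ol, via arylmagnesium alkoxide 11 (not isolated)
Conditions: i-PrMgCl·LiCl (2.1 equiv), THF, -15 °C to rt; then CuI (10 mol%), 8, -30 °C to rt; aq. NH4Cl
Reagents that add atoms: none
Why: The first equivalent of the Grignard reagent deprotonates the 3-OH and the second effects iodine-magnesium exchange, helped by the ortho benzyloxy group; copper-catalysed opening of a terminal epoxide by an aryl Grignard reagent goes at the unsubstituted carbon. No stereocentre is formed or touched, and the iodine fixes the site of the interflavanyl bond.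

Step 9
Reactants: 12 (2R,3R)-7,8-bis(benzyloxy)-2-[4-(benzyloxy)phenyl]-6-{(2R,3R)-3-[2,3-bis(benzyloxy)phenoxy]-3-[4-(benzyloxy)phenyl]-2-hydroxypropyl}chroman-3-ol
Product: 14 hexa-O-benzyl-epioritin-(4β→6)-epioritin-4β-ol, via ring-C-closed hexabenzyl dimer 13 (not isolated)
Conditions: DDQ (2.3 equiv), CH2Cl2/H2O (20:1), 0.01 M, 0 °C to rt
Reagents that add atoms: water, O
Why: Proposed new method: DDQ should abstract hydride from each of the two methylene groups on ring D, because the cation at C4 of ring C (on C6) and the cation at C4 of ring F (on C4a) are each para to one and ortho to the other of the donors O1 of ring F and the 7-benzyloxy oxygen, and no other C-H bond of 12 has two such donors. The closest known reaction types are the DDQ oxidation of flavan-3-ol ethers at C4 with capture by alcohols or water and DDQ-mediated dehydrogenative benzylic arylation; new here are the internal arene as trap and the two events in one flask. Ring C closes by 6-exo-trig attack of C4a of ring A on the exocyclic cationic carbon; C4a is the only free position ortho to O1 and lies para to the 7-benzyloxy group of ring A, so no other six-membered ring can form. C4 of ring C is controlled by C3: allylic 1,3-strain places H3 in the plane of the ring-D cation, the tether through C2 holds ring A over one face and the 3-OH covers the other, so the new bond forms anti to the hydroxyl (3,4-trans, 4β), and a reversible collapse to the 3,4-epoxide would lead to the same result by inversion. C4 of ring F is set by axial attack of water anti to the axial 3-OH of the 2,3-cis ring (4β-OH), as known for 2,3-cis flavan-3-ol ethers. The step needs the arene to win over water at the acyclic cation, which the low water content of CH2Cl2 and the six-membered transition state should secure, while the cation in ring F has no internal partner and waits for water. Further oxidation should be slow because the remaining C4-H bonds of 14 are pseudo-equatorial and poorly aligned with the ring π systems.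

Step 10
Reactants: 14 hexa-O-benzyl-epioritin-(4β→6)-epioritin-4β-ol
Product: 15 epioritin-(4β→6)-epioritin-4β-ol (target)
Conditions: H2 (1 atm), Pd(OH)2/C, THF/MeOH, rt, stopped at full debenzylation
Reagents that add atoms: none
Why: Hydrogenolysis of six aryl benzyl ethers under neutral conditions, the standard unmasking of benzylated proanthocyanidins; without acid, aryl benzyl ethers should be cleaved much faster than the secondary benzylic C4-OH and the cyclic C2-O1 bonds, and no stereocentre is touched.

## Compound list

1 | 2,3-dihydroxybenzaldehyde | O=Cc1cccc(O)c1O | starting material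
2 | 2,3-bis(benzyloxy)benzaldehyde | O=Cc1cccc(OCc2ccccc2)c1OCc1ccccc1 | intermediate
3 | 2,3-bis(benzyloxy)phenyl formate | O=COc1cccc(OCc2ccccc2)c1OCc1ccccc1 | intermediate
4 | 2,3-bis(benzyloxy)phenol | Oc1cccc(OCc2ccccc2)c1OCc1ccccc1 | intermediate
5 | 4-(benzyloxy)benzaldehyde | O=Cc1ccc(OCc2ccccc2)cc1 | starting material
6 | rac-1-[4-(benzyloxy)phenyl]prop-2-en-1-ol | C=CC(O)c1ccc(OCc2ccccc2)cc1 | intermediate
7 | (S)-[4-(benzyloxy)phenyl][(2R)-oxiran-2-yl]methanol, erythro | C(c1ccccc1)Oc1ccc(cc1)[C@H](O)[C@H]1CO1 | intermediate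
8 | (2R)-2-{(R)-[2,3-bis(benzyloxy)phenoxy][4-(benzyloxy)phenyl]methyl}oxirane, threo | C(c1ccccc1)Oc1ccc(cc1)[C@@H](Oc1cccc(OCc2ccccc2)c1OCc1ccccc1)[C@H]1CO1 | intermediate
9 | (2R,3R)-7,8-bis(benzyloxy)-2-[4-(benzyloxy)phenyl]chroman-3-ol (tri-O-benzyl-epioritin, 2,3-cis) | c1cc2c(c(OCc3ccccc3)c1OCc1ccccc1)O[C@H](c1ccc(OCc3ccccc3)cc1)[C@H](O)C2 | intermediate
10 | (2R,3R)-7,8-bis(benzyloxy)-2-[4-(benzyloxy)phenyl]-6-iodochroman-3-ol | Ic1cc2c(c(OCc3ccccc3)c1OCc1ccccc1)O[C@H](c1ccc(OCc3ccccc3)cc1)[C@H](O)C2 | intermediate
11 | C6-chloromagnesio derivative of 9 as its 3-O-chloromagnesium alkoxide | Cl[Mg]c1cc2c(c(OCc3ccccc3)c1OCc1ccccc1)O[C@H](c1ccc(OCc3ccccc3)cc1)[C@H](O[Mg]Cl)C2 | intermediate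
12 | (2R,3R)-7,8-bis(benzyloxy)-2-[4-(benzyloxy)phenyl]-6-{(2R,3R)-3-[2,3-bis(benzyloxy)phenoxy]-3-[4-(benzyloxy)phenyl]-2-hydroxypropyl}chroman-3-ol | C(c1ccccc1)Oc1ccc(cc1)[C@@H](Oc1cccc(OCc2ccccc2)c1OCc1ccccc1)[C@H](O)Cc1cc2c(c(OCc3ccccc3)c1OCc1ccccc1)O[C@H](c1ccc(OCc3ccccc3)cc1)[C@H](O)C2 | intermediate
13 | hexa-O-benzyl-epioritin-(4β→6)-epioritin (both units 2R,3R, ring D 4β on ring C, trans to the 3-OH) | C(c1ccccc1)Oc1ccc(cc1)[C@H]1Oc2c(ccc(OCc3ccccc3)c2OCc2ccccc2)[C@H](c2cc3c(c(OCc4ccccc4)c2OCc2ccccc2)O[C@H](c2ccc(OCc4ccccc4)cc2)[C@H](O)C3)[C@H]1O | intermediate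
14 | hexa-O-benzyl-epioritin-(4β→6)-epioritin-4β-ol (as 13, with a 4β-OH on ring F, trans to its 3-OH) | C(c1ccccc1)Oc1ccc(cc1)[C@H]1Oc2c(ccc(OCc3ccccc3)c2OCc2ccccc2)[C@H](c2cc3c(c(OCc4ccccc4)c2OCc2ccccc2)O[C@H](c2ccc(OCc4ccccc4)cc2)[C@H](O)[C@H]3O)[C@H]1O | intermediate
15 | (2R,3R,4S)-2-(4-hydroxyphenyl)-6-[(2R,3R,4S)-3,7,8-trihydroxy-2-(4-hydroxyphenyl)chroman-4-yl]chromane-3,4,7,8-tetrol | Oc1ccc([C@H]2Oc3c(ccc(O)c3O)[C@H](c3cc4c(c(O)c3O)O[C@H](c3ccc(O)cc3)[C@H](O)[C@H]4O)[C@H]2O)cc1 | target

## Step count and least certain steps

Total steps: 10. The longest linear sequence is 8 steps (steps 3 to 10 from 5; steps 1, 2 and 5 to 10 from 1 are equally long). Epoxide 8 enters twice, in steps 6 and 8. Joining two enantioenriched halves should raise the enantiomeric purity of the dimer, because the minor enantiomer ends up mainly in separable diastereomers.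

**Step 9 (key step, proposed new method).**
- What may go wrong: hydride abstraction may stop after one methylene group or stray to the C2-H bonds. Water may capture the acyclic cation, followed by further oxidation at that carbon. A 1,2-hydride shift from C3 may occur, or the facial selectivity of the ring closure may be imperfect.
- Fallback (known chemistry): it sets out from 9 and comes back at 13. Compound 9 is oxidised with DDQ in the presence of 2-ethoxyethanol to the 4β-(2-ethoxyethoxy) ether F1. F1 is then ionised with TMSOTf in CH2Cl2 at -78 °C in the presence of an excess of 9, whose C6 takes the cation anti to the 3-OH to give 13, now isolated. A separate oxidation of 13 with DDQ in wet CH2Cl2 at its only remaining methylene group gives 14.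

**Step 6.**
- What may go wrong: the Lewis acid may ionise the 4-benzyloxybenzylic C2-O bond before the ring has closed. Attack at the inner oxirane carbon (5-exo) may also compete.
- Fallback: it changes the order of bond formation, sets out from 4 and 7 and comes back at 9. Ortho-bromination of 4 (NBS, catalytic i-Pr2NH, CH2Cl2) gives 6-bromo-2,3-bis(benzyloxy)phenol F2. Its O,C-dianion (n-BuLi, then MgBr2·OEt2 and catalytic CuI) opens the lithium alkoxide of 7 at the unsubstituted oxirane carbon to give the erythro phenol diol F3. An intramolecular Mitsunobu etherification (PPh3, DIAD) then closes O1-C2 with inversion at the benzylic carbon to give 9.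

**Step 5.**
- What may go wrong: partial ionisation of the activated 4-benzyloxybenzylic carbinol would cost configurational integrity at C2.
- Fallback: it forms the C2-O1 bond by metal catalysis, sets out from 6 and 4 and comes back at 8. A 1,3-transposition of 6 (catalytic Re2O7) gives (E)-4-(benzyloxy)cinnamyl alcohol F4, and ClCO2Me/pyridine gives its methyl carbonate F5. Asymmetric allylic etherification of the sodium salt of 4 with [Ir(cod)Cl]2 and a binaphthol-derived phosphoramidite gives the branched (S)-allyl aryl ether F6. Epoxidation with dimethyldioxirane is then followed by hydrolytic kinetic resolution with the enantiomer of (salen)Co(OAc) matched to the unwanted epimer, which leaves 8.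

**Step 10.**
- What may go wrong: the benzylic C4-O bond of ring F may be hydrogenolysed alongside the benzyl ethers.
- Fallback: it moves the reductive step ahead of the introduction of that oxygen, sets out from 13 (isolated as in the fallback to step 9) and comes back at 15. Hydrogenolysis of 13 gives free epioritin-(4β→6)-epioritin F7. TBSCl/imidazole in DMF gives its hexakis(phenolic) silyl ether F8, and DDQ in wet CH2Cl2 gives the 4β-alcohol F9. Et3N·3HF in THF then frees 15 without reduction, acid or base.

## Further compounds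

F1 | step 9 | (2R,3R,4S)-7,8-bis(benzyloxy)-2-[4-(benzyloxy)phenyl]-4-(2-ethoxyethoxy)chroman-3-ol | c1cc2c(c(OCc3ccccc3)c1OCc1ccccc1)O[C@H](c1ccc(OCc3ccccc3)cc1)[C@H](O)[C@H]2OCCOCC
F2 | step 6 | 6-bromo-2,3-bis(benzyloxy)phenol | Oc1c(Br)ccc(OCc2ccccc2)c1OCc1ccccc1
F3 | step 6 | (1S,2R)-3-[3,4-bis(benzyloxy)-2-hydroxyphenyl]-1-[4-(benzyloxy)phenyl]propane-1,2-diol | C(c1ccccc1)Oc1ccc(cc1)[C@H](O)[C@H](O)Cc1ccc(OCc2ccccc2)c(OCc2ccccc2)c1O
F4 | step 5 | (E)-3-[4-(benzyloxy)phenyl]prop-2-en-1-ol | OC/C=C/c1ccc(OCc2ccccc2)cc1
F5 | step 5 | (E)-3-[4-(benzyloxy)phenyl]prop-2-en-1-yl methyl carbonate | COC(=O)OC/C=C/c1ccc(OCc2ccccc2)cc1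
F6 | step 5 | 1,2-bis(benzyloxy)-3-({(1S)-1-[4-(benzyloxy)phenyl]prop-2-en-1-yl}oxy)benzene | C(c1ccccc1)Oc1ccc(cc1)[C@@H](Oc1cccc(OCc2ccccc2)c1OCc1ccccc1)C=C
F7 | step 10 | epioritin-(4β→6)-epioritin | Oc1ccc(cc1)[C@H]1Oc2c(ccc(O)c2O)[C@H](c2cc3c(c(O)c2O)O[C@H](c2ccc(O)cc2)[C@H](O)C3)[C@H]1O
F8 | step 10 | hexakis(phenolic O-tert-butyldimethylsilyl) ether of epioritin-(4β→6)-epioritin | CC(C)(C)[Si](C)(C)Oc1ccc(cc1)[C@H]1Oc2c(ccc(O[Si](C)(C)C(C)(C)C)c2O[Si](C)(C)C(C)(C)C)[C@H](c2cc3c(c(O[Si](C)(C)C(C)(C)C)c2O[Si](C)(C)C(C)(C)C)O[C@H](c2ccc(O[Si](C)(C)C(C)(C)C)cc2)[C@H](O)C3)[C@H]1O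
F9 | step 10 | hexakis(phenolic O-tert-butyldimethylsilyl) ether of epioritin-(4β→6)-epioritin-4β-ol | CC(C)(C)[Si](C)(C)Oc1ccc(cc1)[C@H]1Oc2c(ccc(O[Si](C)(C)C(C)(C)C)c2O[Si](C)(C)C(C)(C)C)[C@H](c2cc3c(c(O[Si](C)(C)C(C)(C)C)c2O[Si](C)(C)C(C)(C)C)O[C@H](c2ccc(O[Si](C)(C)C(C)(C)C)cc2)[C@H](O)[C@H]3O)[C@H]1O
A1 | alternative 1 | 4β-(benzylsulfanyl)-7,8-bis(benzyloxy)-2-[4-(benzyloxy)phenyl]chroman-3-ol (2,3-cis-3,4-trans) | c1cc2c(c(OCc3ccccc3)c1OCc1ccccc1)O[C@H](c1ccc(OCc3ccccc3)cc1)[C@H](O)[C@H]2SCc1ccccc1
A2 | alternative 1 | (2R,3R,4S)-7,8-bis(benzyloxy)-2-[4-(benzyloxy)phenyl]chromane-3,4-diol | c1cc2c(c(OCc3ccccc3)c1OCc1ccccc1)O[C@H](c1ccc(OCc3ccccc3)cc1)[C@H](O)[C@H]2O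
A3 | alternative 2 | 7,8-bis(benzyloxy)-2H-chromen-2-one | O=c1ccc2ccc(OCc3ccccc3)c(OCc3ccccc3)c2o1
A4 | alternative 2 | {(2R,3R)-7,8-bis(benzyloxy)-2-[4-(benzyloxy)phenyl]-3-hydroxychroman-6-yl}boronic acid | OB(O)c1cc2c(c(OCc3ccccc3)c1OCc1ccccc1)O[C@H](c1ccc(OCc3ccccc3)cc1)[C@H](O)C2
A5 | alternative 2 | 7,8-bis(benzyloxy)-4β-{(2R,3R)-7,8-bis(benzyloxy)-2-[4-(benzyloxy)phenyl]-3-hydroxychroman-6-yl}chroman-2-one | O=C1C[C@@H](c2cc3c(c(OCc4ccccc4)c2OCc2ccccc2)O[C@H](c2ccc(OCc4ccccc4)cc2)[C@H](O)C3)c2ccc(OCc3ccccc3)c(OCc3ccccc3)c2O1
A6 | alternative 3 | (2R,3R)-7,8-bis(benzyloxy)-6-{[3,4-bis(benzyloxy)-2-hydroxyphenyl](hydroxy)methyl}-2-[4-(benzyloxy)phenyl]chroman-3-ol (carbinol epimers) | Oc1c(ccc(OCc2ccccc2)c1OCc1ccccc1)C(O)c1cc2c(c(OCc3ccccc3)c1OCc1ccccc1)O[C@H](c1ccc(OCc3ccccc3)cc1)[C@H](O)C2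
A7 | alternative 3 | diethyl (E)-{2-[4-(benzyloxy)phenyl]ethenyl}boronate | CCOB(OCC)/C=C/c1ccc(OCc2ccccc2)cc1
A8 | alternative 3 | (2R,3R)-7,8-bis(benzyloxy)-6-{(E)-1-[3,4-bis(benzyloxy)-2-hydroxyphenyl]-3-[4-(benzyloxy)phenyl]prop-2-en-1-yl}-2-[4-(benzyloxy)phenyl]chroman-3-ol (methine configured as C4 of ring C in 13) | Oc1c(ccc(OCc2ccccc2)c1OCc1ccccc1)[C@H](c1cc2c(c(OCc3ccccc3)c1OCc1ccccc1)O[C@H](c1ccc(OCc3ccccc3)cc1)[C@H](O)C2)/C=C/c1ccc(OCc2ccccc2)cc1
A9 | alternative 3 | C3 epimer of 13 in ring C (2,3-trans-3,4-cis upper unit) | C(c1ccccc1)Oc1ccc(cc1)[C@H]1Oc2c(ccc(OCc3ccccc3)c2OCc2ccccc2)[C@H](c2cc3c(c(OCc4ccccc4)c2OCc2ccccc2)O[C@H](c2ccc(OCc4ccccc4)cc2)[C@H](O)C3)[C@@H]1O
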